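## Retrosynthetic overview

1. Target ⇐ its 8-O-ethyl ether; the last step is a chelation-controlled BCl3 dealkylation.
2. Naphthalene: ring B is a furan that is annulated with 3-methoxybenzyne (which brings ring A) and isomerised by acid to the 4-substituted 1-naphthol.
3. Rings C and D together: intramolecular furan–ynone Diels–Alder/aromatisation of a prochiral di(2-furyl)methane ynone; a chiral Lewis acid selects one of the two enantiotopic furans and so sets C4.
4. Ynone ⇐ methyl 4,4-di(2-furyl)butanoate + ethoxyacetylide; ester ⇐ 2 furan + methyl 4-oxobutanoate.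
5. Ring order: C + D (one operation) → B fused onto preformed A → deprotection.

Ring letters: A = methoxy-bearing benzo ring, B = hydroxy-bearing naphthalene ring, C = cyclohexanone ring, D = catechol ring.

Assumption 1: the sense of induction of the step 3 catalyst cannot be predicted with confidence; the enantiomer used is the one that gives the drawn configuration of 10, as judged from the first run.

Assumption 2: the SMILES strings are authoritative for configuration; the CIP letter at C4 changes along the route because substituent priorities change, while the spatial arrangement stays the same.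

## Route

Step 1
Reactants: 1 furan; 2 methyl 4-oxobutanoate
Product: 4 methyl 4,4-di(furan-2-yl)butanoate, via furyl carbinol 3 (not isolated)
Conditions: TsOH·H2O (5 mol%), 1 (15 equiv), CH2Cl2, 0 °C → rt
Reagents that add atoms: none
Why: Acid-catalysed double Friedel–Crafts reaction at furan C2 (hydroxyalkylation, then alkylation through the furfuryl cation from 3), with the large excess of furan suppressing further attack on the product; the carbon carrying the two identical furyl groups is prochiral and no stereocenter exists yet.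

Step 2
Reactants: 4 methyl 4,4-di(furan-2-yl)butanoate; 5 ethoxyacetylene
Product: 7 1-ethoxy-6,6-di(furan-2-yl)hex-1-yn-3-one, via lithium ethoxyacetylide 6 (not isolated)
Conditions: 5 (2.1 equiv), n-BuLi (2.0 equiv), THF, −78 °C; BF3·OEt2 (2.0 equiv), −78 °C; then 4, −78 °C, 1 h; aq NaHCO3 quench; Et3N-deactivated SiO2
Reagents that add atoms: none
Why: Ester-to-ynone acylation of a lithium acetylide in the presence of BF3·OEt2 (Yamaguchi-type alkynylation), in which the tetrahedral adduct survives at −78 °C and collapses only on quench, so the ynone is not alkynylated twice and the acid-sensitive ynol ether meets only a basic work-up; no stereocenter is formed.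

Step 3
Reactants: 7 1-ethoxy-6,6-di(furan-2-yl)hex-1-yn-3-one
Product: 10 (S)-8-ethoxy-4-(furan-2-yl)-7-(methoxymethoxy)-3,4-dihydronaphthalen-1(2H)-one, via oxanorbornadiene cycloadduct 8 (not isolated), via phenol 9 (not isolated)
Conditions: 3,3-diphenyl-1-(o-tolyl)tetrahydro-1H,3H-pyrrolo[1,2-c][1,3,2]oxazaborole (20 mol%) of the enantiomeric series that gives 10, (CF3SO2)2NH (16 mol%), CH2Cl2 (0.02 M), −78 → −40 °C; then i-Pr2NEt (4 equiv), MOMCl (2 equiv), 0 °C → rt
Reagents that add atoms: chloromethyl methyl ether (MOMCl), COCCl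
Why: Proposed new method: the N-protonated oxazaborolidine binds the ynone carbonyl and shields one face of the conjugated alkyne, so the intramolecular Diels–Alder reaction of a furan (chair-like tether, spectator furyl pseudo-equatorial, nucleophilic furan C5 matched to the electrophilic ethoxy-bearing alkyne carbon) can engage only one of the two enantiotopic furans, which sets C4 and builds rings C and D at once; the oxanorbornadiene 8 then opens at the bridgehead C–O bond whose cation is stabilised by the vinylogous ethoxy group and aromatises to the 7-phenol 9, which is capped in the same pot by O-alkylation; the closest known chemistry is the cationic oxazaborolidine-catalysed enantioselective Diels–Alder reaction of acetylenic ketones and of furans, together with the thermal or Lewis-acid furan–ynone cycloaddition/aromatisation to hydroxy-tetralones.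

Step 4
Reactants: 10 (S)-8-ethoxy-4-(furan-2-yl)-7-(methoxymethoxy)-3,4-dihydronaphthalen-1(2H)-one; 11 3-methoxy-2-(trimethylsilyl)phenyl trifluoromethanesulfonate
Product: 15 (R)-8-ethoxy-7-hydroxy-4-(4-hydroxy-8-methoxynaphthalen-1-yl)-3,4-dihydronaphthalen-1(2H)-one, via 3-methoxybenzyne 12 (not isolated), via oxabicyclic cycloadduct 13 (not isolated), via MOM naphthol 14 (not isolated)
Conditions: 11 (1.5 equiv), CsF (3 equiv), MeCN, rt; concentrate; then conc. aq HCl, MeOH/THF, rt → 40 °C; chromatography
Reagents that add atoms: none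
Why: Aryne–furan Diels–Alder cycloaddition (fluoride-induced 1,2-elimination gives 12) in which the more nucleophilic unsubstituted furan C5 bonds to the aryne carbon remote from OMe and so places OMe peri to the substituted bridgehead (a modest electronic preference opposed by sterics; the distal isomer is removed after aromatisation), followed by acid-catalysed oxabicycle-to-naphthol isomerisation through the tertiary, ortho-methoxy-stabilised benzylic cation with concurrent cleavage of the MOM acetal; C4 is not a reacting centre and keeps its configuration, and the two bridgehead centres vanish on aromatisation.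

Step 5
Reactants: 15 (R)-8-ethoxy-7-hydroxy-4-(4-hydroxy-8-methoxynaphthalen-1-yl)-3,4-dihydronaphthalen-1(2H)-one
Product: 16 (R)-7,8-dihydroxy-4-(4-hydroxy-8-methoxynaphthalen-1-yl)-3,4-dihydronaphthalen-1(2H)-one
Conditions: BCl3 (6 equiv), CH2Cl2, −78 → 0 °C; H2O quench; work-up under argon
Reagents that add atoms: none
Why: Chelation-controlled Lewis-acid ether cleavage: boron is held by the C1 carbonyl and the C7 oxygen (six- and five-membered chelates to the C8 oxygen), so chloride dealkylates only the C8 ethyl ether while the unchelated naphthyl methyl ether survives at or below 0 °C; C4 is untouched.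

## Compound list

1 | furan | c1ccoc1 | starting material
2 | methyl 4-oxobutanoate | COC(=O)CCC=O | starting material
3 | methyl 4-(furan-2-yl)-4-hydroxybutanoate (racemic, not isolated) | COC(=O)CCC(O)c1ccco1 | intermediate
4 | methyl 4,4-di(furan-2-yl)butanoate | COC(=O)CCC(c1ccco1)c1ccco1 | intermediate
5 | ethoxyacetylene | CCOC#C | starting material
6 | lithium ethoxyacetylide (not isolated) | [Li]C#COCC | intermediate
7 | 1-ethoxy-6,6-di(furan-2-yl)hex-1-yn-3-one | CCOC#CC(=O)CCC(c1ccco1)c1ccco1 | intermediate
8 | (4R)-8-ethoxy-4-(furan-2-yl)-2,3,4,7-tetrahydro-4a,7-epoxynaphthalen-1-one, bridgeheads 4a and 7 not assigned (not isolated) | CCOC1=C2C(=O)CC[C@H](c3ccco3)C24OC1C=C4 | intermediate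
9 | (S)-8-ethoxy-4-(furan-2-yl)-7-hydroxy-3,4-dihydronaphthalen-1(2H)-one (not isolated) | o1cccc1[C@H]2CCC(=O)c3c2ccc(O)c3OCC | intermediate
10 | (S)-8-ethoxy-4-(furan-2-yl)-7-(methoxymethoxy)-3,4-dihydronaphthalen-1(2H)-one | o1cccc1[C@H]2CCC(=O)c3c2ccc(OCOC)c3OCC | intermediate
11 | 3-methoxy-2-(trimethylsilyl)phenyl trifluoromethanesulfonate | COc1cccc(OS(=O)(=O)C(F)(F)F)c1[Si](C)(C)C | starting material
12 | 3-methoxybenzyne (not isolated) | COC1=CC=CC#C1 | intermediate
13 | (4S)-8-ethoxy-4-(8-methoxy-1,4-dihydro-1,4-epoxynaphthalen-1-yl)-7-(methoxymethoxy)-3,4-dihydronaphthalen-1(2H)-one, bridgehead epimers (not isolated) | COc1cccc2c1C1([C@H]3CCC(=O)c4c3ccc(OCOC)c4OCC)OC2C=C1 | intermediate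
14 | (R)-8-ethoxy-4-(4-hydroxy-8-methoxynaphthalen-1-yl)-7-(methoxymethoxy)-3,4-dihydronaphthalen-1(2H)-one (not isolated) | COc1cccc2c(O)ccc([C@H]3CCC(=O)c4c3ccc(OCOC)c4OCC)c12 | intermediate
15 | (R)-8-ethoxy-7-hydroxy-4-(4-hydroxy-8-methoxynaphthalen-1-yl)-3,4-dihydronaphthalen-1(2H)-one | COc1cccc2c(O)ccc([C@H]3CCC(=O)c4c3ccc(O)c4OCC)c12 | intermediate
16 | (R)-7,8-dihydroxy-4-(4-hydroxy-8-methoxynaphthalen-1-yl)-3,4-dihydronaphthalen-1(2H)-one | COc1cccc2c(O)ccc([C@H]3CCC(=O)c4c3ccc(O)c4O)c12 | target

## Count and risks

Total steps: 5. Longest linear sequence: 5 (from 1 and 2).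

Three steps most likely to fail:

**Step 3 (group-selective furan–ynone cycloaddition).** The enantiotopic-furan selection is unprecedented; ee may be low, and the ynol ether may not tolerate the strong acid. The ee is read on 10 by chiral HPLC and the absolute configuration confirmed by X-ray or ECD. Fallback: set out from 7 and drop catalyst control in favour of a racemic cyclisation plus resolution. Me2AlCl (1.1 equiv, CH2Cl2, −78 → 0 °C) drives the same cycloaddition to the racemic oxanorbornadiene F1, which aromatises to racemic 8-ethoxy-4-(furan-2-yl)-7-hydroxy-3,4-dihydronaphthalen-1(2H)-one F2. F2 is resolved by preparative chiral SFC (amylose tris(3,5-dimethylphenylcarbamate) phase, CO2/MeOH). The (S)-enantiomer is 9, which is capped with MOMCl/i-Pr2NEt as in step 3, and the route is rejoined at 9 and then 10.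

**Step 4 (aryne regiochemistry and acid isomerisation).** The branched substituent on the furan may push the methoxy group to the distal position. In addition, loss of the C4 proton from the benzylic cation would erode ee, so the ee of 15 is checked. Fallback: set out from 10 and use a more strongly polarised aryne, then exchange the functional group. 2-(Trimethylsilyl)-1,3-phenylene bis(trifluoromethanesulfonate) with CsF in MeCN gives 3-(trifluoromethanesulfonyloxy)benzyne F3. Its strong inductive bias directs furan C5 to the remote aryne carbon and gives the proximal oxabicyclic aryl triflate F4. S–O cleavage with Et4NOH (dioxane/H2O, rt) gives the oxabicyclic phenol F5. MeI/K2CO3 (acetone) methylates F5 to 13, where the route is rejoined; the acid treatment of step 4 then gives 15.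

**Step 5 (selective de-ethylation).** An ethyl ether cleaves more slowly than a methyl ether; forcing conditions could also remove the naphthyl methyl group. Fallback: set out from 9 (isolated from step 3 before capping) and remove the ethyl group before any methyl ether is present. BCl3 (CH2Cl2, −78 → −20 °C) gives the catechol (S)-4-(furan-2-yl)-7,8-dihydroxy-3,4-dihydronaphthalen-1(2H)-one F6. MOMCl/i-Pr2NEt gives the bis-MOM ether F7. Cycloaddition with 12 (from 11/CsF, MeCN) gives the oxabicycle F8. HCl/MeOH isomerises F8 to the bis-MOM naphthol F9 and removes both acetals, arriving directly at 16.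

Further compounds

F1 | step 3 | racemic 8-ethoxy-4-(furan-2-yl)-2,3,4,7-tetrahydro-4a,7-epoxynaphthalen-1-one | CCOC1=C2C(=O)CCC(c3ccco3)C24OC1C=C4
F2 | step 3 | racemic 8-ethoxy-4-(furan-2-yl)-7-hydroxy-3,4-dihydronaphthalen-1(2H)-one | CCOc1c(O)ccc2c1C(=O)CCC2c1ccco1
F3 | step 4 | 3-(trifluoromethanesulfonyloxy)benzyne | O=S(=O)(OC1=CC=CC#C1)C(F)(F)F
F4 | step 4 | (4S)-8-ethoxy-7-(methoxymethoxy)-4-[8-(trifluoromethanesulfonyloxy)-1,4-dihydro-1,4-epoxynaphthalen-1-yl]-3,4-dihydronaphthalen-1(2H)-one | O=S(=O)(Oc1cccc2c1C1([C@H]3CCC(=O)c4c3ccc(OCOC)c4OCC)OC2C=C1)C(F)(F)F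
F5 | step 4 | (4S)-8-ethoxy-4-(8-hydroxy-1,4-dihydro-1,4-epoxynaphthalen-1-yl)-7-(methoxymethoxy)-3,4-dihydronaphthalen-1(2H)-one | Oc1cccc2c1C1([C@H]3CCC(=O)c4c3ccc(OCOC)c4OCC)OC2C=C1
F6 | step 5 | (S)-4-(furan-2-yl)-7,8-dihydroxy-3,4-dihydronaphthalen-1(2H)-one | o1cccc1[C@H]2CCC(=O)c3c2ccc(O)c3O
F7 | step 5 | (S)-4-(furan-2-yl)-7,8-bis(methoxymethoxy)-3,4-dihydronaphthalen-1(2H)-one | o1cccc1[C@H]2CCC(=O)c3c2ccc(OCOC)c3OCOC
F8 | step 5 | (4S)-4-(8-methoxy-1,4-dihydro-1,4-epoxynaphthalen-1-yl)-7,8-bis(methoxymethoxy)-3,4-dihydronaphthalen-1(2H)-one | COc1cccc2c1C1([C@H]3CCC(=O)c4c3ccc(OCOC)c4OCOC)OC2C=C1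
F9 | step 5 | (R)-4-(4-hydroxy-8-methoxynaphthalen-1-yl)-7,8-bis(methoxymethoxy)-3,4-dihydronaphthalen-1(2H)-one | COc1cccc2c(O)ccc([C@H]3CCC(=O)c4c3ccc(OCOC)c4OCOC)c12
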